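The numbers in the tables are calculated from invented constants, and the scatter is random.

Set two flasks side by side, the west run and the south-east run. They hold the same E and the same J, and the south-east run has twice the Q. Here are the flasks, the readings and the questions.

| setting | west | north-west | north-east | south-east | south |
|---|---|---|---|---|---|
| E | 0.0500 M | 0.0250 M | 0.0250 M | 0.0500 M | 0.0500 M |
| Q | 0.0600 M | 0.0350 M | 0.0600 M | 0.120 M | 0.210 M |
| J | 2.50 × 10⁻⁴ M | 2.50 × 10⁻⁴ M | 2.50 × 10⁻⁴ M | 2.50 × 10⁻⁴ M | 2.50 × 10⁻⁴ M |
| time |  |  |  |  | 6.4 min |

| run | time / min | [Z] / M |
|---|---|---|
| west run | 1.3 | 0.0099 |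
| west run | 2.6 | 0.0144 |
| west run | 3.8 | 0.0179 |
| west run | 5.1 | 0.0191 |
| west run | 6.4 | 0.0202 |
| north-west run | 1.3 | 0.0046 |
| north-west run | 2.6 | 0.0075 |
| north-west run | 3.8 | 0.0086 |
| north-west run | 5.1 | 0.0098 |
| north-west run | 6.4 | 0.0098 |
| north-east run | 1.3 | 0.0056 |
| north-east run | 2.6 | 0.0098 |
| north-east run | 3.8 | 0.0111 |
| north-east run | 5.1 | 0.0118 |
| north-east run | 6.4 | 0.0132 |
| south-east run | 1.3 | 0.0153 |
| south-east run | 2.6 | 0.0196 |
| south-east run | 3.8 | 0.0238 |
| south-east run | 5.1 | 0.0246 |
| south-east run | 6.4 | 0.0255 |

(each reading ± 8 × 10⁻⁴ M)

- Overall: E + Q -> Z, with J as catalyst.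
- Constant volume, constant temperature.
- The analysis sees a species whether free or bound.
- An order is taken over about fifteen percent of the charge, up and down.

- apparent order in [E] of the starting rate, round the charge of the west run (the rate where two percent of its E have turned into Z) (one fixed amount of Z, the same in the runs compared)
- apparent order in [Q] of the starting rate, round the charge of the west run (the rate where two percent of its E have turned into Z)
- Z in the south run at 6.4 min, as a share of the E charged

Apply a bench rule. With equal E, compare Z at the same early time; the ratio of Z follows the ratio of Q raised to the order. At 1.3 min the south-east run reads 0.0153 M and the west run reads 0.0099 M. Divide the logarithm of that Z ratio by the logarithm of the Q ratio: 0.628. Call this the first-reading exponent, the apparent order in Q read at the earliest reading. The scatter of the two readings puts about 0.139 on it.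

Now look for the border of the rule. It needs charges that have barely moved. Divide each first reading by its E charge: the west run reads Z at 19.8 % of its E, the south-east run at 30.6 %. That is no true start, so the real value may lie somewhat higher. Check what Q used up does to the ratio. The mean Q over that first stretch still stands at a ratio of 2.04. At 6.4 min the Z ratio has sunk to 1.26, which would give an exponent of 0.336. The rule has clearly stopped working there, so keep the first reading and drop the last. My own figure for the order in Q is 0.628.

The forecast parts from this. It gives 0.93 in E, 0.93 in Q and 62 % for the south run, holding that the “apparent orders from the first points are therefore misleading”. Its order in Q is higher than mine.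

The flask gives 1.0 in E, 0.64 in Q and 61.6 % for the south run.

    J + E + Q → Z + J (51180 L² mol⁻² min⁻¹)
    2 E → Oz (6.780 L mol⁻¹ min⁻¹)
    2 Q ⇌ Q2, settled at all times (50.70 L mol⁻¹)

The exponent 0.628, a reading with its scatter, lies close to the flask's order, and the forecast's order stands above it. The joining of pairs of Q holds the order down: without that joining the order in Q is 1.0. Now carry the exponent to the north-west run. Start from the south-east rate of 0.018 M min⁻¹, take half the E at first order, and scale by the Q ratio raised to the exponent. That predicts 0.00414 M min⁻¹, and the flask gives 0.0040 M min⁻¹.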